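**Strategy.** Labdane numbering: C4 carries both CH2OH groups, C5 and C10 are the ring-fusion carbons, C9 carries the side chain, C8 the formyl group. Everything rests on closing ring A at C4–C5 and ring B at C10–C9 in one enantioselective organo-SOMO radical bicyclization of an acyclic dienal. The step exploits three features: the C4 bis(hydroxymethyl) carbon is the α-carbon of an aldehyde (later doubled by aldol–Cannizzaro), the trans ring fusion maps onto an E-trisubstituted C5=C10 alkene, and the C8 formyl carbon onto an allylsilane terminus. The precursor is a linear C13 aldehyde carrying both alkenes, a CH2SiMe3 group and a protected two-carbon arm.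

Key step: step 8

Remark: the imidazolidinone enantiomer in step 8 is assigned from the usual face-shielding model of the enamine radical cation; its antipode would be used if the sense of induction proved opposite. 3-Bromofuran-2(5H)-one is taken as commercially available.

Step 1
Reactants: 1 hept-6-yn-1-ol
Product: 2 tert-butyl(hept-6-yn-1-yloxy)dimethylsilane
Conditions: TBSCl, imidazole, DMF, rt
Reagents that add atoms: tert-butyldimethylsilyl chloride CC(C)(C)[Si](C)(C)Cl
Why: Standard silyl ether formation masks the primary alcohol (the future C18 aldehyde) against the organometallic steps that follow.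

Step 2
Reactants: 2 tert-butyl(hept-6-yn-1-yloxy)dimethylsilane
Product: 5 (E)-9-(tert-butyldimethylsilyloxy)-4-methylnon-3-en-1-ol, via alkenyldimethylalane 3 (not isolated), via lithium butyl(alkenyl)dimethylaluminate 4 (not isolated)
Conditions: Me3Al, Cp2ZrCl2 (0.25 equiv), CH2Cl2, 0 °C → rt; n-BuLi, THF, −78 °C; ethylene oxide, −78 °C → rt
Reagents that add atoms: trimethylaluminium C[Al](C)C; ethylene oxide C1CO1
Why: Negishi zirconium-catalysed carboalumination adds CH3 and Al syn across the terminal alkyne, and the derived alanate opens ethylene oxide with retention at the alkenyl carbon, which fixes the E geometry of the future C5=C10 alkene.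

Step 3
Reactants: 5 (E)-9-(tert-butyldimethylsilyloxy)-4-methylnon-3-en-1-ol
Product: 6 tert-butyl{[(E)-9-iodo-6-methylnon-6-en-1-yl]oxy}dimethylsilane
Conditions: I2, PPh3, imidazole, CH2Cl2, 0 °C
Reagents that add atoms: iodine II
Why: Appel-type (Garegg–Samuelsson) iodination of the primary alcohol under buffered conditions should leave the silyl ether and the alkene untouched.

Step 4
Reactants: 6 tert-butyl{[(E)-9-iodo-6-methylnon-6-en-1-yl]oxy}dimethylsilane, 7 2,3-dihydrofuran
Product: 9 tert-butyl{[(E)-9-(4,5-dihydrofuran-2-yl)-6-methylnon-6-en-1-yl]oxy}dimethylsilane, via 5-lithio-2,3-dihydrofuran 8 (not isolated)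
Conditions: 7, t-BuLi, THF, −78 → 0 °C; then 6, −30 °C → rt
Reagents that add atoms: none
Why: α-Lithiation of the cyclic enol ether gives a vinyllithium that is alkylated by the unhindered primary iodide in an SN2 reaction; the ring locks the enol ether geometry that step 5 transfers to the C8=C9 alkene.

Step 5
Reactants: 9 tert-butyl{[(E)-9-(4,5-dihydrofuran-2-yl)-6-methylnon-6-en-1-yl]oxy}dimethylsilane
Product: 11 (3Z,7E)-13-(tert-butyldimethylsilyloxy)-8-methyl-4-[(trimethylsilyl)methyl]trideca-3,7-dien-1-yl acetate, via chloromagnesium alkoxide 10 (not isolated)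
Conditions: Me3SiCH2MgCl (3 equiv), NiCl2(PPh3)2 (5 mol%), PhMe, 80 °C; then Ac2O, 0 °C → rt
Reagents that add atoms: (trimethylsilyl)methylmagnesium chloride C[Si](C)(C)C[Mg]Cl; acetic anhydride CC(=O)OC(C)=O
Why: Nickel-catalysed Kumada-type coupling at the enol ether C–O bond with a Grignard reagent lacking β-hydrogens should proceed with retention, so CH2SiMe3 ends up cis to the hydroxyethyl arm (C7 and C11 trans), and the alkoxide is acetylated in the same flask.

Step 6
Reactants: 11 (3Z,7E)-13-(tert-butyldimethylsilyloxy)-8-methyl-4-[(trimethylsilyl)methyl]trideca-3,7-dien-1-yl acetate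
Product: 12 (3Z,7E)-13-hydroxy-8-methyl-4-[(trimethylsilyl)methyl]trideca-3,7-dien-1-yl acetate
Conditions: TBAF, AcOH, THF, 0 °C → rt
Reagents that add atoms: none
Why: Fluoride cleaves the primary silyl ether, and acetic acid buffering should keep the acetate and the allylsilane intact.

Step 7
Reactants: 12 (3Z,7E)-13-hydroxy-8-methyl-4-[(trimethylsilyl)methyl]trideca-3,7-dien-1-yl acetate
Product: 13 (3Z,7E)-8-methyl-13-oxo-4-[(trimethylsilyl)methyl]trideca-3,7-dien-1-yl acetate
Conditions: Dess–Martin periodinane, NaHCO3, CH2Cl2, 0 °C → rt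
Reagents that add atoms: none
Why: Buffered Dess–Martin oxidation gives the aldehyde without over-oxidation and without acid that could protodesilylate the allylsilane.

Step 8
Reactants: 13 (3Z,7E)-8-methyl-13-oxo-4-[(trimethylsilyl)methyl]trideca-3,7-dien-1-yl acetate
Product: 14 2-[(1R,4aR,5S,8aR)-5-formyl-8a-methyl-2-methylidenedecahydronaphthalen-1-yl]ethyl acetate
Conditions: (2R,5R)-2-tert-butyl-3-methyl-5-(1-naphthylmethyl)imidazolidin-4-one·TFA (30 mol%), Cu(OTf)2 (2.5 equiv, slow addition), NaTFA (2 equiv), i-PrCN/DME, rt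
Reagents that add atoms: none
Why: Proposed new method: condensation of 13 with the imidazolidinone gives an (E)-enamine that Cu(OTf)2 oxidises by one electron to a 3π radical cation; its electrophilic α-carbon (C4) adds to C5 of the E-trisubstituted C5=C10 alkene in a 6-endo-trig mode (closing ring A through the C4–C5 bond), the tertiary C10 radical closes ring B by a second 6-endo-trig addition to C9 of the allylsilane, and the β-silyl C8 radical is oxidised by a second Cu(OTf)2 to a cation that loses the silyl group as the 8(17)-methylidene before the iminium is hydrolysed. The closest known reaction types are the organo-SOMO enantioselective polyene cyclization (terminated by arenes) and the organo-SOMO intramolecular α-allylation of aldehydes with allylsilanes; merging these two termination modes in one cascade is the untested element. The chair–chair transition state should translate the E geometry of C5=C10 into the trans ring fusion (C5–H anti to C10–CH3) and the C8=C9 geometry (C7 and C11 trans) into an equatorial C9 side chain, while the 1-naphthylmethyl group of the (2R,5R) catalyst shields the Si face of C4 so that C5 bonds to its Re face and fixes the absolute configuration; the C4 centre itself is erased in step 9. The step needs 6-endo over 5-exo attack (secured by the fully substituted C10 and C8 and by the tertiary radicals formed), oxidation of the enamine in preference to the allylsilane (secured by the low oxidation potential of the enamine and slow addition of the oxidant) and survival of the allylsilane (secured by NaTFA buffering and no added strong acid).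

Step 9
Reactants: 14 2-[(1R,4aR,5S,8aR)-5-formyl-8a-methyl-2-methylidenedecahydronaphthalen-1-yl]ethyl acetate
Product: 15 2-[(1R,4aS,8aS)-5,5-bis(hydroxymethyl)-8a-methyl-2-methylidenedecahydronaphthalen-1-yl]ethan-1-ol
Conditions: aq. CH2O (37%, excess), KOH, MeOH/H2O, 50 °C
Reagents that add atoms: formaldehyde C=O
Why: In this Tollens reaction, crossed aldol addition of the α-branched aldehyde to formaldehyde creates the quaternary C4 and crossed Cannizzaro hydride transfer then reduces the now non-enolisable aldehyde; hydroxide also cleaves the acetate, and C4 becomes non-stereogenic, so its configuration in 14 is irrelevant.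

Step 10
Reactants: 15 2-[(1R,4aS,8aS)-5,5-bis(hydroxymethyl)-8a-methyl-2-methylidenedecahydronaphthalen-1-yl]ethan-1-ol
Product: 16 isopropylidene acetal of 15 (spiro 2,2-dimethyl-1,3-dioxane across the two C4 hydroxymethyl groups; side-chain primary OH free; (1R,4aS,8aS) core)
Conditions: 2,2-dimethoxypropane, PPTS (cat.), acetone, rt; aqueous work-up
Reagents that add atoms: 2,2-dimethoxypropane COC(C)(C)OC
Why: Only the 1,3-diol can form a six-membered cyclic acetal under thermodynamic control, and any mixed acetal at the side-chain hydroxyl should be lost on aqueous work-up.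

Step 11
Reactants: 16 isopropylidene acetal of 15
Product: 17 side-chain primary iodide of 16 (2-iodoethyl arm at C9)
Conditions: I2, PPh3, imidazole, CH2Cl2, 0 °C
Reagents that add atoms: iodine II
Why: Appel-type iodination of the only free (primary) hydroxyl under imidazole buffering should leave the acetal and the exocyclic alkene untouched.

Step 12
Reactants: 17 side-chain primary iodide of 16, 18 3-bromofuran-2(5H)-one
Product: 21 3-{2-[(1R,4aS,8aS)-5,5-bis(hydroxymethyl)-8a-methyl-2-methylidenedecahydronaphthalen-1-yl]ethyl}furan-2(5H)-one isopropylidene acetal, via primary alkyllithium 19 (not isolated), via lithium B-alkyl-B-methoxy-9-BBN borinate 20 (not isolated)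
Conditions: t-BuLi (2.1 equiv), Et2O, −78 °C; B-OMe-9-BBN, THF, −78 °C → rt; then 18, Pd(dppf)Cl2 (5 mol%), AsPh3, aq. K3PO4, DMF, rt
Reagents that add atoms: none
Why: Iodine–lithium exchange and transfer to boron give an ate complex that undergoes B-alkyl Suzuki–Miyaura coupling with the α-bromo unsaturated lactone; the organolithium cannot cyclise onto the 8(17)-alkene because only 4-exo or 5-endo modes are available.

Step 13
Reactants: 21 butenolide acetal with 8(17)-alkene
Product: 23 3-{2-[(1R,2R,4aS,8aS)-2-(hydroxymethyl)-5,5-bis(hydroxymethyl)-8a-methyldecahydronaphthalen-1-yl]ethyl}furan-2(5H)-one 5,5-isopropylidene acetal (CH2OH at C8 axial and cis to the C10 methyl), via B-alkyl-9-BBN 22 (not isolated)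
Conditions: 9-BBN (3 equiv), THF, rt → 50 °C; then NaBO3·4H2O, THF/H2O, rt
Reagents that add atoms: sodium perborate [Na+].[Na+].O[B-]1(O)OO[B-](O)(O)OO1
Why: Anti-Markovnikov hydroboration of the electron-rich 1,1-disubstituted alkene should occur from the face opposite the axial C10 methyl (placing C17 axial), 9-BBN being inert to the lactone and its electron-poor alkene, and perborate oxidises the C–B bond with retention.

Step 14
Reactants: 23 primary alcohol (C17 axial)
Product: 24 3-{2-[(1R,2R,4aS,8aS)-2-formyl-5,5-bis(hydroxymethyl)-8a-methyldecahydronaphthalen-1-yl]ethyl}furan-2(5H)-one 5,5-isopropylidene acetal (axial formyl)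
Conditions: Dess–Martin periodinane, NaHCO3, CH2Cl2, 0 °C → rt
Reagents that add atoms: none
Why: Dess–Martin oxidation converts the hindered primary alcohol into the aldehyde under near-neutral conditions that the butenolide and the acetal tolerate.

Step 15
Reactants: 24 axial aldehyde acetal
Product: 26 3-{2-[(1R,2S,4aS,8aS)-2-formyl-5,5-bis(hydroxymethyl)-8a-methyldecahydronaphthalen-1-yl]ethyl}furan-2(5H)-one (target), via C8-epimeric diol aldehyde 25 (not isolated)
Conditions: 1 M aq. HCl/THF (1:3), 40 °C
Reagents that add atoms: none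
Why: Aqueous acid hydrolyses the isopropylidene acetal and, through the enol, should equilibrate the axial formyl group (syn-axial to the C10 methyl) to the equatorial C8 epimer, which is the thermodynamic configuration of the target.

**Compound list**

1 | hept-6-yn-1-ol | OCCCCCC#C | starting material
2 | tert-butyl(hept-6-yn-1-yloxy)dimethylsilane | CC(C)(C)[Si](C)(C)OCCCCCC#C | intermediate
3 | (E)-[7-(tert-butyldimethylsilyloxy)-2-methylhept-1-en-1-yl]dimethylalane | CC(C)(C)[Si](C)(C)OCCCCC/C(C)=C/[Al](C)C | intermediate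
4 | lithium butyl[(E)-7-(tert-butyldimethylsilyloxy)-2-methylhept-1-en-1-yl]dimethylaluminate | [Li+].CC(C)(C)[Si](C)(C)OCCCCC/C(C)=C/[Al-](C)(C)CCCC | intermediate
5 | (E)-9-(tert-butyldimethylsilyloxy)-4-methylnon-3-en-1-ol | CC(C)(C)[Si](C)(C)OCCCCC/C(C)=C/CCO | intermediate
6 | tert-butyl{[(E)-9-iodo-6-methylnon-6-en-1-yl]oxy}dimethylsilane | CC(C)(C)[Si](C)(C)OCCCCC/C(C)=C/CCI | intermediate
7 | 2,3-dihydrofuran | C1CC=CO1 | starting material
8 | 5-lithio-2,3-dihydrofuran | [Li]C1=CCCO1 | intermediate
9 | tert-butyl{[(E)-9-(4,5-dihydrofuran-2-yl)-6-methylnon-6-en-1-yl]oxy}dimethylsilane | CC(C)(C)[Si](C)(C)OCCCCC/C(C)=C/CCC1=CCCO1 | intermediate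
10 | chloromagnesium (3Z,7E)-13-(tert-butyldimethylsilyloxy)-8-methyl-4-[(trimethylsilyl)methyl]trideca-3,7-dien-1-olate | CC(C)(C)[Si](C)(C)OCCCCC/C(C)=C/CC/C(C[Si](C)(C)C)=C/CCO[Mg]Cl | intermediate
11 | (3Z,7E)-13-(tert-butyldimethylsilyloxy)-8-methyl-4-[(trimethylsilyl)methyl]trideca-3,7-dien-1-yl acetate | CC(C)(C)[Si](C)(C)OCCCCC/C(C)=C/CC/C(C[Si](C)(C)C)=C/CCOC(C)=O | intermediate
12 | (3Z,7E)-13-hydroxy-8-methyl-4-[(trimethylsilyl)methyl]trideca-3,7-dien-1-yl acetate | OCCCCC/C(C)=C/CC/C(C[Si](C)(C)C)=C/CCOC(C)=O | intermediate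
13 | (3Z,7E)-8-methyl-13-oxo-4-[(trimethylsilyl)methyl]trideca-3,7-dien-1-yl acetate | O=CCCCC/C(C)=C/CC/C(C[Si](C)(C)C)=C/CCOC(C)=O | intermediate
14 | 2-[(1R,4aR,5S,8aR)-5-formyl-8a-methyl-2-methylidenedecahydronaphthalen-1-yl]ethyl acetate | C[C@@]12CCC[C@H](C=O)[C@H]1CCC(=C)[C@H]2CCOC(C)=O | intermediate
15 | 2-[(1R,4aS,8aS)-5,5-bis(hydroxymethyl)-8a-methyl-2-methylidenedecahydronaphthalen-1-yl]ethan-1-ol | C[C@@]12CCCC(CO)(CO)[C@H]1CCC(=C)[C@H]2CCO | intermediate
16 | isopropylidene acetal of 15 (spiro 2,2-dimethyl-1,3-dioxane at C4, side-chain OH free) | C[C@@]12CCCC3(COC(C)(C)OC3)[C@H]1CCC(=C)[C@H]2CCO | intermediate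
17 | side-chain primary iodide of 16 | C[C@@]12CCCC3(COC(C)(C)OC3)[C@H]1CCC(=C)[C@H]2CCI | intermediate
18 | 3-bromofuran-2(5H)-one | O=C1OCC=C1Br | starting material
19 | primary alkyllithium from 17 | C[C@@]12CCCC3(COC(C)(C)OC3)[C@H]1CCC(=C)[C@H]2CC[Li] | intermediate
20 | lithium B-alkyl-B-methoxy-9-borabicyclo[3.3.1]nonane borinate from 19 | [Li+].C[C@@]12CCCC3(COC(C)(C)OC3)[C@H]1CCC(=C)[C@H]2CC[B-]1(OC)C2CCCC1CCC2 | intermediate
21 | 3-{2-[(1R,4aS,8aS)-5,5-bis(hydroxymethyl)-8a-methyl-2-methylidenedecahydronaphthalen-1-yl]ethyl}furan-2(5H)-one isopropylidene acetal | C[C@@]12CCCC3(COC(C)(C)OC3)[C@H]1CCC(=C)[C@H]2CCC1=CCOC1=O | intermediate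
22 | B-alkyl-9-borabicyclo[3.3.1]nonane from 21 (boron on C17, C8–H trans to the C10 methyl) | C[C@@]12CCCC3(COC(C)(C)OC3)[C@H]1CC[C@@H](CB3C4CCCC3CCC4)[C@H]2CCC1=CCOC1=O | intermediate
23 | 3-{2-[(1R,2R,4aS,8aS)-2-(hydroxymethyl)-5,5-bis(hydroxymethyl)-8a-methyldecahydronaphthalen-1-yl]ethyl}furan-2(5H)-one 5,5-isopropylidene acetal | C[C@@]12CCCC3(COC(C)(C)OC3)[C@H]1CC[C@@H](CO)[C@H]2CCC1=CCOC1=O | intermediate
24 | 3-{2-[(1R,2R,4aS,8aS)-2-formyl-5,5-bis(hydroxymethyl)-8a-methyldecahydronaphthalen-1-yl]ethyl}furan-2(5H)-one 5,5-isopropylidene acetal (axial formyl) | C[C@@]12CCCC3(COC(C)(C)OC3)[C@H]1CC[C@@H](C=O)[C@H]2CCC1=CCOC1=O | intermediate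
25 | 3-{2-[(1R,2R,4aS,8aS)-2-formyl-5,5-bis(hydroxymethyl)-8a-methyldecahydronaphthalen-1-yl]ethyl}furan-2(5H)-one (C8 epimer of the target) | C[C@@]12CCCC(CO)(CO)[C@H]1CC[C@@H](C=O)[C@H]2CCC1=CCOC1=O | intermediate
26 | 3-{2-[(1R,2S,4aS,8aS)-2-formyl-5,5-bis(hydroxymethyl)-8a-methyldecahydronaphthalen-1-yl]ethyl}furan-2(5H)-one | C[C@@]12CCCC(CO)(CO)[C@H]1CC[C@H](C=O)[C@H]2CCC1=CCOC1=O | target

**Step count.** Total: 15 steps. Longest linear sequence: 15 steps (from hept-6-yn-1-ol).

**Steps most likely to fail**

1. Step 8 (bears the label). The allylsilane may be protodesilylated before ring B closes, the C10 radical may be oxidised before it cyclises, or facial control may be insufficient.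

2. Step 12. β-Hydride elimination or protodeboronation of the alkylborinate, or base-induced degradation of the bromolactone, may outrun the cross-coupling. The fallback sets out from 17. Alkylation of the lithium enolate of the known α-(phenylthio)-γ-butyrolactone (LiHMDS, THF/HMPA) gives the α-alkyl-α-phenylthio lactone F1 (mixture at the α-carbon). NaIO4 oxidises it to the sulfoxide F2, and thermolysis in toluene (syn-elimination toward the ring CH2) gives the butenolide, coming back to the route at 21.

3. Step 13. Hydroboration of the hindered alkene may be sluggish, borane may attack the lactone, or peroxide may open or add to the butenolide during oxidation.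

**Further compounds**

F1 | step 12 | 3-(phenylthio)-3-(2-decalinylethyl)dihydrofuran-2(3H)-one bearing the acetal-protected core of 17 | C[C@@]12CCCC3(COC(C)(C)OC3)[C@H]1CCC(=C)[C@H]2CCC1(Sc2ccccc2)CCOC1=O
F2 | step 12 | sulfoxide of F1 | C[C@@]12CCCC3(COC(C)(C)OC3)[C@H]1CCC(=C)[C@H]2CCC1(S(=O)c2ccccc2)CCOC1=O
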